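**Retrosynthetic overview**

1. Target 18 ⇐ 17 (hydrogenolysis of the two benzyl ethers) ⇐ 16 (methylation of the C2' phenol).
2. 16 ⇐ 9 + 14 + CO (Dötz benzannulation on the finished chromone): the alkyne carbons become C1' and C6', the carbene carbon C5', the vinyl carbons C4' and C3', and CO becomes C2'. The feature used is ring B itself: oxygen on C2', C3', C4' and C5', with O–C2' para to O–C5' and C6' as the only CH, so that C1' lies between a phenol carbon and a CH.
3. 9 ⇐ 3-iodochromone 7 (Sonogashira coupling, desilylation) ⇐ enaminone 6 (iodocyclisation closes ring C) ⇐ acetophenone 5 ⇐ phloroacetophenone 1 (dibenzylation, Elbs oxidation for the C6 oxygen, methylation).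
4. 14 ⇐ (Z)-1,2-dimethoxyethene 10 + Cr(CO)6 11 (Fischer carbene synthesis).
5. Ring order: ring A comes with 1, ring C is closed in step 5, ring B in step 9.

Key step: step 9

Remark on the chemistry: 1,2-dimethoxyethene is supplied as a cis/trans mixture, and the route assumes the (Z) isomer 10 is available pure by fractionation; because the vinyl geometry disappears when ring B aromatises, (E) material would converge on the same phenol 16.

**Route**

Step 1
Reactants: 1 1-(2,4,6-trihydroxyphenyl)ethanone (phloroacetophenone)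
Product: 2 1-[2,4-bis(benzyloxy)-6-hydroxyphenyl]ethanone
Conditions: BnBr (2.1 equiv), K2CO3, DMF, rt
Reagents that add atoms: benzyl bromide, BrCc1ccccc1
Why: Williamson etherification, in which the para hydroxyl and one of the two equivalent ortho hydroxyls are alkylated while the last ortho hydroxyl stays hydrogen-bonded to the acetyl carbonyl and is left free.

Step 2
Reactants: 2 1-[2,4-bis(benzyloxy)-6-hydroxyphenyl]ethanone
Product: 4 1-[2,4-bis(benzyloxy)-3,6-dihydroxyphenyl]ethanone, via aryl potassium sulfate 3 (not isolated)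
Conditions: K2S2O8, aq NaOH, pyridine, 0 °C → rt; then aq HCl, 80 °C
Reagents that add atoms: potassium peroxydisulfate, [K+].[K+].[O-]S(=O)(=O)OOS(=O)(=O)[O-]
Why: Elbs persulfate oxidation, in which the phenoxide of 2 attacks peroxydisulfate through its free para carbon (C3, between the two benzyloxy groups) to give sulfate 3, and acid hydrolysis of the S–O bond frees the para-hydroquinone.

Step 3
Reactants: 4 1-[2,4-bis(benzyloxy)-3,6-dihydroxyphenyl]ethanone
Product: 5 1-[2,4-bis(benzyloxy)-6-hydroxy-3-methoxyphenyl]ethanone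
Conditions: MeI (1.1 equiv), K2CO3, acetone, Ar, rt
Reagents that add atoms: iodomethane, CI
Why: selective Williamson methylation, since the C6 hydroxyl is chelated to the acetyl carbonyl and much less nucleophilic, so one equivalent of MeI should etherify only the C3 hydroxyl.

Step 4
Reactants: 5 1-[2,4-bis(benzyloxy)-6-hydroxy-3-methoxyphenyl]ethanone
Product: 6 (E)-1-[2,4-bis(benzyloxy)-6-hydroxy-3-methoxyphenyl]-3-(dimethylamino)prop-2-en-1-one
Conditions: Me2NCH(OMe)2, toluene, 90 °C
Reagents that add atoms: N,N-dimethylformamide dimethyl acetal, COC(OC)N(C)C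
Why: condensation of the acetyl methyl group with the amide acetal gives the (E)-enaminone (a vinylogous amide), the standard chromone precursor, and the chelated phenol is not touched.

Step 5
Reactants: 6 (E)-1-[2,4-bis(benzyloxy)-6-hydroxy-3-methoxyphenyl]-3-(dimethylamino)prop-2-en-1-one
Product: 7 5,7-bis(benzyloxy)-3-iodo-6-methoxy-4H-chromen-4-one
Conditions: I2, CHCl3, rt
Reagents that add atoms: iodine, II
Why: Gammill iodocyclisation, in which iodination at the enaminone α-carbon, 6-endo attack of the phenol oxygen on the iminium carbon and loss of dimethylamine close ring C as the 3-iodochromone.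

Step 6
Reactants: 7 5,7-bis(benzyloxy)-3-iodo-6-methoxy-4H-chromen-4-one
Product: 8 5,7-bis(benzyloxy)-6-methoxy-3-[(trimethylsilyl)ethynyl]-4H-chromen-4-one
Conditions: HC≡CSiMe3, PdCl2(PPh3)2 (cat.), CuI (cat.), Et3N, THF, rt
Reagents that add atoms: trimethylsilylacetylene, C#C[Si](C)(C)C
Why: Sonogashira coupling at the vinylic C3–I bond, which adds readily to zerovalent palladium; a tertiary amine is used so that the electrophilic chromone C2 is not attacked.

Step 7
Reactants: 8 5,7-bis(benzyloxy)-6-methoxy-3-[(trimethylsilyl)ethynyl]-4H-chromen-4-one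
Product: 9 5,7-bis(benzyloxy)-3-ethynyl-6-methoxy-4H-chromen-4-one
Conditions: TBAF, AcOH, THF, 0 °C
Reagents that add atoms: none
Why: fluoride-induced protodesilylation of the alkynylsilane, buffered with acetic acid so that the base-sensitive pyranone ring is not opened.

Step 8
Reactants: 10 (Z)-1,2-dimethoxyethene; 11 chromium hexacarbonyl, Cr(CO)6
Product: 14 pentacarbonyl[(Z)-1,2-dimethoxyvinyl(methoxy)carbene]chromium, via (Z)-1,2-dimethoxyvinyllithium 12 (not isolated), via lithium acylchromate 13 (not isolated)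
Conditions: t-BuLi, THF, −78 °C; add to Cr(CO)6, THF, −78 → 0 °C; evaporate; Me3OBF4, CH2Cl2, 0 °C
Reagents that add atoms: trimethyloxonium tetrafluoroborate, C[O+](C)C.F[B-](F)(F)F
Why: Fischer carbene synthesis, that is α-lithiation of the enol ether with retention of the double-bond geometry, addition of the vinyllithium to a CO ligand of Cr(CO)6 to give the acylchromate and O-methylation by the Meerwein salt, with the low temperature holding back β-elimination of lithium methoxide from 12.

Step 9
Reactants: 9 5,7-bis(benzyloxy)-3-ethynyl-6-methoxy-4H-chromen-4-one; 14 pentacarbonyl[(Z)-1,2-dimethoxyvinyl(methoxy)carbene]chromium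
Product: 16 5,7-bis(benzyloxy)-3-(2-hydroxy-3,4,5-trimethoxyphenyl)-6-methoxy-4H-chromen-4-one, via Cr(CO)3 arene complex 15 (not isolated)
Conditions: 14 (1.5 equiv), THF (0.05 M), Ar, 50 °C; then air, daylight, Et2O/MeCN, rt
Reagents that add atoms: none
Why: Thermal loss of one cis CO from 14 opens a site on zerovalent chromium for alkyne 9, which inserts with its CH terminus bonded to the carbene carbon (C5'–C6') to give a vinylcarbene; CO insertion then gives the chromium-bound dienylketene (C1'–C2'), and attack of the ketene carbon on the methoxy-bearing vinyl β-carbon (C2'–C3') followed by tautomerisation of the cyclohexadienone delivers ring B as the C2' phenol, first held on Cr(CO)3 (15) and freed by air. This is the Dötz benzannulation of an alkenyl(alkoxy)carbene complex with a terminal alkyne; α-alkoxyalkenyl complexes such as dihydropyranyl carbenes are established partners, and the added β-methoxy group is the untested element. Ring B closes by 6π-electrocyclisation of the dienylketene on the chromium template, and no stereocenter is formed. The step needs one orientation of alkyne insertion, which the terminal alkyne secures: the bulky chromonyl group turns away from the carbene carbon and so ends next to the CO-derived carbon, between C2'–OH and C6'–H. It also needs CO insertion to outrun cyclopentannulation, which chromium, an alkenyl carbene and THF at moderate temperature all favour. The chromone enone, the benzyl ethers and the methoxy groups are spectators, and the crowded C3–C1' bond is already present in 9 as the bond from C3 to the alkyne.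

Step 10
Reactants: 16 5,7-bis(benzyloxy)-3-(2-hydroxy-3,4,5-trimethoxyphenyl)-6-methoxy-4H-chromen-4-one
Product: 17 5,7-bis(benzyloxy)-6-methoxy-3-(2,3,4,5-tetramethoxyphenyl)-4H-chromen-4-one
Conditions: MeI, K2CO3, acetone, 50 °C
Reagents that add atoms: iodomethane, CI
Why: Williamson methylation of the only free phenol; the benzyl ethers and the chromone are stable to K2CO3 in acetone.

Step 11
Reactants: 17 5,7-bis(benzyloxy)-6-methoxy-3-(2,3,4,5-tetramethoxyphenyl)-4H-chromen-4-one
Product: 18 irisjaponin A, 5,7-dihydroxy-6-methoxy-3-(2,3,4,5-tetramethoxyphenyl)-4H-chromen-4-one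
Conditions: H2 (1 atm), 10% Pd/C, EtOAc/MeOH, rt
Reagents that add atoms: none
Why: hydrogenolysis of the two aryl benzyl ethers over Pd/C, stopped after two equivalents of H2 because the trisubstituted, vinylogous-ester C2=C3 bond of the isoflavone is reduced much more slowly.

**Compound list**

1 | 1-(2,4,6-trihydroxyphenyl)ethanone | CC(=O)c1c(O)cc(O)cc1O | starting material
2 | 1-[2,4-bis(benzyloxy)-6-hydroxyphenyl]ethanone | CC(=O)c1c(O)cc(OCc2ccccc2)cc1OCc1ccccc1 | intermediate
3 | potassium 3-acetyl-2,6-bis(benzyloxy)-4-hydroxyphenyl sulfate (not isolated) | CC(=O)c1c(O)cc(OCc2ccccc2)c(OS(=O)(=O)[O-])c1OCc1ccccc1.[K+] | intermediate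
4 | 1-[2,4-bis(benzyloxy)-3,6-dihydroxyphenyl]ethanone | CC(=O)c1c(O)cc(OCc2ccccc2)c(O)c1OCc1ccccc1 | intermediate
5 | 1-[2,4-bis(benzyloxy)-6-hydroxy-3-methoxyphenyl]ethanone | CC(=O)c1c(O)cc(OCc2ccccc2)c(OC)c1OCc1ccccc1 | intermediate
6 | (E)-1-[2,4-bis(benzyloxy)-6-hydroxy-3-methoxyphenyl]-3-(dimethylamino)prop-2-en-1-one | CN(C)/C=C/C(=O)c1c(O)cc(OCc2ccccc2)c(OC)c1OCc1ccccc1 | intermediate
7 | 5,7-bis(benzyloxy)-3-iodo-6-methoxy-4H-chromen-4-one | Ic1coc2cc(OCc3ccccc3)c(OC)c(OCc3ccccc3)c2c1=O | intermediate
8 | 5,7-bis(benzyloxy)-6-methoxy-3-[(trimethylsilyl)ethynyl]-4H-chromen-4-one | C[Si](C)(C)C#Cc1coc2cc(OCc3ccccc3)c(OC)c(OCc3ccccc3)c2c1=O | intermediate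
9 | 5,7-bis(benzyloxy)-3-ethynyl-6-methoxy-4H-chromen-4-one | C#Cc1coc2cc(OCc3ccccc3)c(OC)c(OCc3ccccc3)c2c1=O | intermediate
10 | (Z)-1,2-dimethoxyethene | CO/C=C\OC | starting material
11 | chromium hexacarbonyl, Cr(CO)6 | O=C=[Cr](=C=O)(=C=O)(=C=O)(=C=O)=C=O | starting material
12 | (Z)-1,2-dimethoxyvinyllithium (not isolated) | [Li]/C(OC)=C/OC | intermediate
13 | lithium pentacarbonyl[(Z)-2,3-dimethoxyacryloyl]chromate (not isolated) | [Li+].[O-]C(=[Cr](=C=O)(=C=O)(=C=O)(=C=O)=C=O)/C(OC)=C/OC | intermediate
14 | pentacarbonyl[(Z)-1,2-dimethoxyvinyl(methoxy)carbene]chromium | COC(=[Cr](=C=O)(=C=O)(=C=O)(=C=O)=C=O)/C(OC)=C/OC | intermediate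
15 | tricarbonylchromium η6 complex of phenol 16, Cr(CO)3 bound to ring B (not isolated; SMILES gives the arene and the Cr(CO)3 fragment as two parts) | COc1cc(-c2coc3cc(OCc4ccccc4)c(OC)c(OCc4ccccc4)c3c2=O)c(O)c(OC)c1OC.O=C=[Cr](=C=O)=C=O | intermediate
16 | 5,7-bis(benzyloxy)-3-(2-hydroxy-3,4,5-trimethoxyphenyl)-6-methoxy-4H-chromen-4-one | COc1cc(-c2coc3cc(OCc4ccccc4)c(OC)c(OCc4ccccc4)c3c2=O)c(O)c(OC)c1OC | intermediate
17 | 5,7-bis(benzyloxy)-6-methoxy-3-(2,3,4,5-tetramethoxyphenyl)-4H-chromen-4-one | COc1cc(-c2coc3cc(OCc4ccccc4)c(OC)c(OCc4ccccc4)c3c2=O)c(OC)c(OC)c1OC | intermediate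
18 | irisjaponin A, 5,7-dihydroxy-6-methoxy-3-(2,3,4,5-tetramethoxyphenyl)-4H-chromen-4-one | COc1cc(-c2coc3cc(O)c(OC)c(O)c3c2=O)c(OC)c(OC)c1OC | target

**Step count**

Total: 11 steps. Longest linear sequence: 10 steps (steps 1–7 and 9–11, from 1); the carbene branch is one step (step 8).

**Steps most likely to fail**

Step 9. The alkyne may insert without the CO insertion that should follow, leading to cyclopentannulation or furan formation. The two methoxy donors on the vinyl group make the carbene less electrophilic and bind the remaining CO ligands more firmly, and slow CO loss would also let the ethynylchromone oligomerise at the metal. Fallback from 7 back to 17, with ring B brought in intact by cross-coupling: bought 1,2,3,4-tetramethoxybenzene is brominated (NBS, MeCN, rt) to 1-bromo-2,3,4,5-tetramethoxybenzene F1. Miyaura borylation (B2pin2, PdCl2(dppf), KOAc, dioxane, 85 °C) gives 4,4,5,5-tetramethyl-2-(2,3,4,5-tetramethoxyphenyl)-1,3,2-dioxaborolane F2. Suzuki–Miyaura coupling of F2 with 7 (Pd(OAc)2, SPhos, K3PO4, toluene/H2O, 80 °C) should give 17, and step 11 completes the synthesis.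

Step 8. In 12 the lithium and the β-methoxy group are anti, so β-elimination of lithium methoxide can outrun the addition to Cr(CO)6 once the mixture is warmed; α-deprotonation may also be incomplete at −78 °C. Fallback from 11 back to 14, with no vinyllithium involved:
- Bought methyl methoxyacetate is formylated (HCO2Me, NaH, THF, 0 °C) to sodium (Z)-2,3-dimethoxy-3-oxoprop-1-en-1-olate F3.
- O-methylation (Me2SO4, DMF) gives methyl (Z)-2,3-dimethoxyacrylate F4; either alkene geometry would serve.
- Saponification (LiOH, THF/H2O, then careful acidification) gives (Z)-2,3-dimethoxyacrylic acid F5.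
- Oxalyl chloride (cat. DMF, CH2Cl2, 0 °C) gives (Z)-2,3-dimethoxyacryloyl chloride F6.
- Cr(CO)6 11 is reduced with NaC10H8 (sodium naphthalenide) in THF at −78 °C to disodium pentacarbonylchromate Na2Cr(CO)5 F7.
- F7 is acylated by F6 to sodium pentacarbonyl[(Z)-2,3-dimethoxyacryloyl]chromate F8, and Me3OBF4 in CH2Cl2 then gives 14.

Step 2. Conversion may be low at the hindered para carbon, the hydroquinone sulfate may be over-oxidised to quinone-derived tars, and the benzyl ethers may be partly cleaved during the hot acid hydrolysis. Fallback from 2 back to 4, through the quinone: Teuber oxidation of 2 with (KSO3)2NO (KH2PO4 buffer, acetone/H2O, rt) should give 2-acetyl-3,5-bis(benzyloxy)cyclohexa-2,5-diene-1,4-dione F9. Reduction with Na2S2O4 (EtOAc/H2O, rt) then gives hydroquinone 4.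

**Further compounds**

F1 | step 9 | 1-bromo-2,3,4,5-tetramethoxybenzene | COc1cc(Br)c(OC)c(OC)c1OC
F2 | step 9 | 4,4,5,5-tetramethyl-2-(2,3,4,5-tetramethoxyphenyl)-1,3,2-dioxaborolane | COc1cc(B2OC(C)(C)C(C)(C)O2)c(OC)c(OC)c1OC
F3 | step 8 | sodium (Z)-2,3-dimethoxy-3-oxoprop-1-en-1-olate | COC(=O)/C(OC)=C/[O-].[Na+]
F4 | step 8 | methyl (Z)-2,3-dimethoxyacrylate | COC(=O)/C(OC)=C/OC
F5 | step 8 | (Z)-2,3-dimethoxyacrylic acid | OC(=O)/C(OC)=C/OC
F6 | step 8 | (Z)-2,3-dimethoxyacryloyl chloride | ClC(=O)/C(OC)=C/OC
F7 | step 8 | disodium pentacarbonylchromate, Na2Cr(CO)5 | [Na+].[Na+].O=C=[Cr-2](=C=O)(=C=O)(=C=O)=C=O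
F8 | step 8 | sodium pentacarbonyl[(Z)-2,3-dimethoxyacryloyl]chromate | [Na+].[O-]C(=[Cr](=C=O)(=C=O)(=C=O)(=C=O)=C=O)/C(OC)=C/OC
F9 | step 2 | 2-acetyl-3,5-bis(benzyloxy)cyclohexa-2,5-diene-1,4-dione | CC(=O)C1=C(OCc2ccccc2)C(=O)C(OCc2ccccc2)=CC1=O
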